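## Structural features

The target is a mixed sesquiterpene–neolignan ether. A trans-fused eudesmane decalin (ring A = C1–C5 and C10, ring B = C5–C10) is joined through an oxygen on C4 to O-2 of the biaryl of honokiol (3',5-diallylbiphenyl-2,4'-diol), whose 4'-OH stays free. The decalin has four stereocentres; C4, C5 and C10 are contiguous and C7 lies 1,3 to C5. C4 is fully substituted (aryloxy α-equatorial, C15 methyl β-axial), C5 carries an α-hydrogen, C10 is quaternary with a β-axial methyl, and C7 bears a β-equatorial 2-hydroxyprop-2-yl group, so the C15 and C14 methyls are syn-diaxial on the β face of ring A. The fragile groups are the two allylarenes (migration into conjugation under strong base and heat; reactive towards hydrogenation, hydroboration, carbenes and electrophilic metals), the tertiary alkyl aryl ether and the tertiary C11 carbinol (both ionise in acid), and the free phenol. The real difficulty is the C4–O bond: a hindered ortho-aryl phenol oxygen has to be placed, with one configuration, on a tertiary carbon next to the ring fusion, where ionising conditions would give eudesmenes or C-alkylation and a Williamson or SNAr reaction has no handle. Everything else (C5, C7, C10, both carbocycles and the whole biaryl) is available in the natural products β-eudesmol (1) and honokiol (5). The key step exploits two features: C4 carries an oxygen and a one-carbon branch (C15) on the same atom, which is the retron of an α-aryloxy acid built on the C4 carbonyl of the 15-nor ketone, and the axial C10 methyl shields the β face of C4.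

## Logic of the disconnections

15 ⇒ 14. The O11–Si and O4'–Si bonds are cut last. The tertiary alcohol and the second phenol must be masked through the carbenoid, hydride and sulfonylation steps, and two silyl ethers fall together in one fluoride operation. Nothing is gained in skeleton. The forward step must be non-acidic (the C4–O ether and the C11 carbinol ionise in acid) and must not move the allyl double bonds.

14 ⇒ 13 ⇒ 12. The C15–H bond is traced to a C15–O sulfonate (13) and then to the primary alcohol (12). C15 has to arrive oxidised because the key step brings it in as a carboxyl carbon. The forward step is an SN2 hydride displacement at an axial neopentyl carbon; C4 has no hydrogen, so elimination cannot compete and the C4 configuration is not touched.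

12 ⇒ 11. C15 is raised to the acid level, which exposes the α-aryloxy acid retron. The forward reduction must spare two terminal alkenes and two silyl ethers, which rules out borane and hydrogenation.

11 ⇒ 4 + 6 + 7. The C4–O(aryl) and C4–C15 bonds are cut together. This is the strategic cut: it separates the molecule into its two natural-product halves plus a one-carbon unit, so the synthesis is convergent and C4 is the only stereocentre to be made. The forward step needs two events on the α face of C4 (carbonyl addition, then substitution with inversion), a single phenoxide nucleophile (hence the 4'-O-silyl group of 6), no competing alkoxide (hence the 11-O-silyl group of 4), and no free dichlorocarbene near the allyl groups.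

4 ⇒ 2 ⇒ 1. The C4 carbonyl is traced to the C4=C15 alkene (oxidative cleavage) and the O11–Si bond to the free carbinol. C15 of 1 is thus excised and later returned from 7; the price is accepted because the returning carbon brings the C4 oxygen substituent and its configuration with it. The forward cleavage must be neutral so that C5, now α to a carbonyl, keeps the trans fusion.

6 ⇒ 5. The O4'–Si bond is cut. The forward step must distinguish the two phenols of 5.

## Other disconnections considered

Alternative 1: Cut C1–C10 and C4–C5 of ring A, taking the decalin back to a monocyclic chiral-pool ketone.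
- **Forward key step:** (5R)-dihydrocarvone A1 (either C2 epimer) is condensed with a chiral 1-arylethylamine. The more substituted secondary enamine adds to ethyl vinyl ketone A2 on the face set by the auxiliary, creating quaternary C10 with its methyl β. After hydrolysis, a base-mediated aldol condensation closes ring A to (+)-α-cyperone A3.
- **In its favour:** a well-understood, auxiliary-controlled annulation from cheap materials, stereoconvergent in A1, that installs C15 directly as a methyl group. On supply security and on the oxidation level of C15 it is the equal or the better of the chosen plan.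
- **Against it here:** A3 stops far from 15. The C3 carbonyl must be removed, the C4=C5 alkene turned into a 5α-hydrogen and an oxygenated C4, and the isopropenyl group hydrated at C11. The C4–O aryl bond, the one hard bond, is not addressed.
- **Comparison:** structurally it rebuilds ring A, C10 and C7, which the chosen plan takes intact from 1. Mechanistically it is more secure than the chosen key step, but only for bonds that need no synthesis. In step count it adds on the order of six or more operations before the etherification problem is reached, so it would only be attractive if 1 were unavailable.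

Alternative 2: Cut C6–C7, C5–C10, C11–O and C4–O(H), tracing the whole bicyclic diol to acyclic (2E,6E)-farnesyl diphosphate A4.
- **Forward key step:** a class I sesquiterpene synthase ionises A4, closes the ten-membered ring (C6–C7) and hydroxylates C11. Reprotonation of the macrocyclic dienol then forms C5–C10 (both six-membered rings), and hydroxyl capture at C4 gives cryptomeridiol A5.
- **In its favour:** all four stereocentres, the 4α-oxygen and the 4β-methyl would arise in one operation with enzyme-set configuration and no redox traffic at C15. On stereochemical certainty at C4 and on economy of skeleton construction it is better than the chosen plan.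
- **Against it here:** the C4 oxygen arrives as O–H, so the ether would have to be made by arylating a very hindered tertiary alkoxide with the arene as electrophile. 5 has no leaving group or activation at C-2, so the biaryl would have to be built afterwards from a halogenated arene, and the less hindered C11–OH would have to be masked first. The enzyme and A4 are not shelf reagents on a preparative scale.
- **Comparison:** the skeleton is the same but the oxygen substituent is the wrong one. The polarity of the C4–O union is inverted (terpene oxygen as nucleophile, arene as electrophile), whereas the chosen plan uses the natural phenoxide of 5 and keeps 5 intact. One step reaches A5, but protection, O-arylation, biaryl coupling, allylation and deprotection make the total no shorter, and the hardest bond becomes harder.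

Alternative 3: Cut C2–C3 of ring A and C4–O, going back to elemol A6 as its 11-O-triethylsilyl ether A7 and to 4-bromo-2-iodophenol A8.
- **Forward key step:** palladium(II) with a quinone re-oxidant activates the vinyl group of A7. The isopropenyl terminus C3 attacks C2 in a chair-like interrupted Cope process, the developing C4 cation is captured by the oxygen of A8, and β-hydride loss from C1–Pd leaves the 1,2-alkene of 4α-(4-bromo-2-iodophenoxy)-11-triethylsilyloxy-eudesm-1-ene A9.
- **In its favour:** A6 is a cheap chiral-pool material, and ring A and the C4–O bond would form in one step. C15 is a methyl from the outset, so the three redox steps after the chosen key step disappear. On redox economy it is better; in overall step count it is roughly equal.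
- **Against it here:** intermolecular capture of the cationic centre by a phenol oxygen in this manifold has no close analogy. The expected competitors are completion of the Cope rearrangement, proton loss to eudesmadienes and C-alkylation of the phenol. A8 is an electron-poor, weak O-nucleophile, and its C–I bond is not innocent towards the palladium(0) formed after β-hydride elimination. The C4 configuration would rest on anti addition in one particular chair.
- **Comparison:** it makes a ring that 1 already contains and rebuilds 5 late: after A9 the alkene must be saturated without touching the halides, followed by two cross-couplings and desilylation. The risk sits in an unprecedented reaction type, whereas the chosen plan stretches an established three-component reaction to a hindered case. Both come to about eight steps.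

Key step: step 4

Assumptions and checks:
- **Site selectivity in step 3:** silylation of 5 with a bulky silyl chloride is taken to favour the 4'-OH, which should be both the less shielded and the slightly more acidic phenol. The regioisomer and the bis-ether are assumed separable by chromatography.
- **Structures:** 4, 6 and 11 carry the same configurations at C5, C7 and C10 as 15, the free phenol of 6 is O-2, and the C4 arrangement of 11 (aryloxy α, carboxyl β) maps onto 15. No structural correction was needed.
- **Design refinement:** the aryl O–Si bond of 6 is the weak point under hydroxide. Trichloromethide is therefore made with an amide base at −78 °C, and hydroxide is used only for a short, cold hydrolysis at the end. TIPS is kept because it is the most base-resistant common aryl silyl ether and leaves with TES in one fluoride step.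

## Route

Step 1
Reactants: 1 (+)-β-eudesmol [eudesm-4(15)-en-11-ol; 5α-H, 7β-(2-hydroxyprop-2-yl), 10β-CH3]
Product: 2 11-triethylsilyloxyeudesm-4(15)-ene
Conditions: TESOTf, 2,6-lutidine, CH2Cl2, −78 → 0 °C
Reagents that add atoms: triethylsilyl trifluoromethanesulfonate, CC[Si](CC)(CC)OS(=O)(=O)C(F)(F)F
Why: O-silylation of a tertiary alcohol with a silyl triflate and a hindered pyridine base; the exocyclic alkene is inert and no stereocentre is touched.

Step 2
Reactants: 2 11-triethylsilyloxyeudesm-4(15)-ene
Product: 4 11-O-triethylsilyl-15-nor-eudesman-4-one (5α-H; trans-decalone), via spiro ozonide 3 (not isolated)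
Conditions: O3, CH2Cl2, −78 °C; then PPh3, −78 → 20 °C
Reagents that add atoms: ozone, [O-][O+]=O
Why: Ozonolysis of the only alkene (cycloaddition, cycloreversion and recombination to ozonide 3, then P(III) reduction) removes C15 as formaldehyde; the medium is neutral, so C5 next to the new carbonyl keeps the trans fusion and the TES ether survives.

Step 3
Reactants: 5 honokiol (3',5-diallylbiphenyl-2,4'-diol)
Product: 6 4'-O-triisopropylsilylhonokiol (free 2-OH)
Conditions: TIPSCl (1.0 equiv), imidazole, CH2Cl2, 0 °C
Reagents that add atoms: triisopropylsilyl chloride, CC(C)[Si](Cl)(C(C)C)C(C)C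
Why: Imidazole-promoted silyl ether formation; the bulky silyl chloride should prefer the 4'-OH, which has only a flexible ortho-allyl neighbour and is expected to be the more acidic phenol, over the 2-OH beside the twisted biaryl axis.

Step 4
Reactants: 4 11-O-triethylsilyl-15-nor-eudesman-4-one; 6 4'-O-triisopropylsilylhonokiol; 7 chloroform
Product: 11 4α-aryloxy-11-O-TES-4'-O-TIPS-eudesman-15-oic acid [aryloxy = 4-allyl-2-(3-allyl-4-triisopropylsilyloxyphenyl)phenoxy; carboxyl β-axial], via lithium trichloromethylcarbinolate 8 (not isolated), via spiro gem-dichloroepoxide 9 (not isolated), via α-aryloxy acyl chloride 10 (not isolated)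
Conditions: 4, CHCl3 (1.5 equiv), LiHMDS (1.2 equiv, added last), THF, −78 °C; then sodium phenoxide of 6 (from NaH; 2.5 equiv), THF–DMPU, −78 → 20 °C; then aq. LiOH, 0 °C; pH 5 work-up
Reagents that add atoms: lithium hydroxide, [Li+].[OH-] (its oxygen becomes the carboxyl OH; C15 comes from reactant 7)
Why: Lithium trichloromethide, made from 7 and LiHMDS at −78 °C in the presence of 4, adds to the C4 carbonyl from the α (equatorial) side because the β-axial trajectory runs into the axial C10 methyl, giving carbinolate 8 with oxygen β and CCl3 α. On warming with the sodium phenoxide of 6 in a dipolar medium the alkoxide displaces one chloride to give the transient spiro dichloroepoxide 9, the phenoxide oxygen opens it at C4 from the α face with inversion, the resulting α-chloro alkoxide loses chloride to give acyl chloride 10, and cold aqueous LiOH converts this into acid 11. The closest known reaction type is the Bargellini reaction in its Jocic–Reeve form, which joins ketones, chloroform and phenols to α-aryloxy acids; it is run here in stages so that hydroxide is absent while the C–C and C–O bonds form. No ring of the product is closed: the only ring formed is the three-membered epoxide of 9 (3-exo-tet closure), and it is opened again in the same flask. The one new stereocentre, C4, is fixed by two α-face events, the carbonyl addition steered by the C10 methyl and the stereospecific backside opening of the axial C–O bond, so the aryloxy group ends α-equatorial and the carboxyl β-axial. The step needs O-attack by a single phenoxide (secured by the 4'-O-silyl group and the dipolar aprotic medium), no competing alkoxide (11-O-TES) and no free dichlorocarbene near the allyl groups (carbenoid made cold with only a slight excess of base; phenoxide is too weak a base to deprotonate residual 7). Enolisation towards C5 is limited by adding the amide base last to the ketone–chloroform mixture.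

Step 5
Reactants: 11 4α-aryloxy-11-O-TES-4'-O-TIPS-eudesman-15-oic acid
Product: 12 4α-aryloxy-11-O-TES-4'-O-TIPS-eudesman-15-ol (CH2OH β-axial)
Conditions: LiAlH4, THF, 0 → 45 °C; Rochelle salt work-up
Reagents that add atoms: none
Why: Hydride reduction of a carboxylic acid by LiAlH4; isolated terminal alkenes, aryl ethers and trialkylsilyl ethers are not reduced, borane is avoided because it would hydroborate the allyl groups, and C4 is quaternary so its configuration cannot change.

Step 6
Reactants: 12 4α-aryloxy-11-O-TES-4'-O-TIPS-eudesman-15-ol
Product: 13 4α-aryloxy-11-O-TES-4'-O-TIPS-eudesman-15-yl methanesulfonate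
Conditions: MsCl, Et3N, CH2Cl2, −20 → 0 °C
Reagents that add atoms: methanesulfonyl chloride, CS(=O)(=O)Cl
Why: Sulfonylation through sulfene, which is small enough to reach the axial neopentyl hydroxyl; the phenol and the tertiary alcohol are masked, so only O-15 reacts.

Step 7
Reactants: 13 4α-aryloxy-11-O-TES-4'-O-TIPS-eudesman-15-yl methanesulfonate
Product: 14 11-O-triethylsilyl-4'-O-triisopropylsilyl ether of the target (4β-CH3, 4α-aryloxy)
Conditions: LiEt3BH, THF, 0 → 65 °C
Reagents that add atoms: none
Why: SN2 displacement of a primary sulfonate by the strongly nucleophilic triethylborohydride, a reagent suited to neopentyl centres; C4 has no hydrogen, so E2 is impossible, and no stereocentre is involved.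

Step 8
Reactants: 14 11-O-triethylsilyl-4'-O-triisopropylsilyl ether of the target
Product: 15 target, 4α-[4-allyl-2-(3-allyl-4-hydroxyphenyl)phenoxy]eudesman-11-ol (4β-CH3, 5α-H, 7β-side chain, 10β-CH3)
Conditions: TBAF, THF, 0 → 40 °C; aq. NH4Cl
Reagents that add atoms: none
Why: Fluoride-mediated Si–O cleavage removes the aryl TIPS ether quickly and the tertiary TES ether on gentle warming; the conditions are non-acidic, so the tertiary aryl ether and the C11 carbinol are safe, and short exposure at ≤40 °C should not move the allyl double bonds.

## Compound list

1 | (+)-β-eudesmol, eudesm-4(15)-en-11-ol (5α-H, 7β-side chain, 10β-CH3) | C=C1CCC[C@]2(C)CC[C@@H](C(C)(C)O)C[C@H]21 | starting material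
2 | 11-triethylsilyloxyeudesm-4(15)-ene | C=C1CCC[C@]2(C)CC[C@@H](C(C)(C)O[Si](CC)(CC)CC)C[C@H]21 | intermediate
3 | spiro ozonide (1,2,4-trioxolane spanning C4 and C15 of 2; both C4 epimers) | O1COOC12CCC[C@]3(C)CC[C@@H](C(C)(C)O[Si](CC)(CC)CC)C[C@H]32 | intermediate
4 | 11-O-triethylsilyl-15-nor-eudesman-4-one | O=C1CCC[C@]2(C)CC[C@@H](C(C)(C)O[Si](CC)(CC)CC)C[C@H]21 | intermediate
5 | honokiol | C=CCc1ccc(O)c(-c2ccc(O)c(CC=C)c2)c1 | starting material
6 | 4'-O-triisopropylsilylhonokiol | C=CCc1ccc(O)c(-c2ccc(O[Si](C(C)C)(C(C)C)C(C)C)c(CC=C)c2)c1 | intermediate
7 | chloroform | ClC(Cl)Cl | starting material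
8 | lithium 4α-(trichloromethyl)-11-triethylsilyloxy-15-nor-eudesman-4β-olate | [Li+].[O-][C@@]1(C(Cl)(Cl)Cl)CCC[C@]2(C)CC[C@@H](C(C)(C)O[Si](CC)(CC)CC)C[C@H]21 | intermediate
9 | 15,15-dichloro-4β,15-epoxy-11-triethylsilyloxyeudesmane (epoxide O β, CCl2 α) | O1[C@@]3(C1(Cl)Cl)CCC[C@]2(C)CC[C@@H](C(C)(C)O[Si](CC)(CC)CC)C[C@H]23 | intermediate
10 | 4α-aryloxy-11-O-TES-4'-O-TIPS-eudesman-15-oyl chloride | C=CCc1ccc(O[C@]2(C(=O)Cl)CCC[C@]3(C)CC[C@@H](C(C)(C)O[Si](CC)(CC)CC)C[C@H]32)c(-c2ccc(O[Si](C(C)C)(C(C)C)C(C)C)c(CC=C)c2)c1 | intermediate
11 | 4α-aryloxy-11-O-TES-4'-O-TIPS-eudesman-15-oic acid | C=CCc1ccc(O[C@]2(C(=O)O)CCC[C@]3(C)CC[C@@H](C(C)(C)O[Si](CC)(CC)CC)C[C@H]32)c(-c2ccc(O[Si](C(C)C)(C(C)C)C(C)C)c(CC=C)c2)c1 | intermediate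
12 | 4α-aryloxy-11-O-TES-4'-O-TIPS-eudesman-15-ol | C=CCc1ccc(O[C@]2(CO)CCC[C@]3(C)CC[C@@H](C(C)(C)O[Si](CC)(CC)CC)C[C@H]32)c(-c2ccc(O[Si](C(C)C)(C(C)C)C(C)C)c(CC=C)c2)c1 | intermediate
13 | 4α-aryloxy-11-O-TES-4'-O-TIPS-eudesman-15-yl methanesulfonate | C=CCc1ccc(O[C@]2(COS(C)(=O)=O)CCC[C@]3(C)CC[C@@H](C(C)(C)O[Si](CC)(CC)CC)C[C@H]32)c(-c2ccc(O[Si](C(C)C)(C(C)C)C(C)C)c(CC=C)c2)c1 | intermediate
14 | 11-O-triethylsilyl-4'-O-triisopropylsilyl ether of the target | C=CCc1ccc(O[C@]2(C)CCC[C@]3(C)CC[C@@H](C(C)(C)O[Si](CC)(CC)CC)C[C@H]32)c(-c2ccc(O[Si](C(C)C)(C(C)C)C(C)C)c(CC=C)c2)c1 | intermediate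
15 | 4α-[4-allyl-2-(3-allyl-4-hydroxyphenyl)phenoxy]eudesman-11-ol | C=CCc1ccc(O[C@]2(C)CCC[C@]3(C)CC[C@@H](C(C)(C)O)C[C@H]32)c(-c2ccc(O)c(CC=C)c2)c1 | target

## Step count and least certain steps

Total: 8 steps. Longest linear sequence: 7 steps (steps 1, 2, 4, 5, 6, 7, 8); the branch from 5 has 6 (steps 3–8).

**Step 4 (key step).** Several processes could erode it.
- The carbonyl addition could reverse on warming, leading to carbene attack on the phenoxide ring or the allyl groups.
- The hindered ortho-aryl phenoxide may be too slow at the crowded C4, so that chloride or adventitious hydroxide captures the dichloroepoxide.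
- Facial selectivity in the carbonyl addition could be incomplete.
- The aryl O–Si bond could be lost under base.

Fallback, from 4 and 6, returning at 12: dimethylsulfonium methylide (Me3S+ I−, n-BuLi, THF, −10 °C) should add to the C4 carbonyl from the same α face (Corey–Chaykovsky) to give the spiro-epoxide 4β,15-epoxy-11-triethylsilyloxyeudesmane F1 (oxygen β, CH2 α). Lewis-acid-catalysed opening of F1 at its tertiary carbon by the phenol 6 (catalytic BF3·OEt2, CH2Cl2, −78 °C), with inversion, would then give 12 directly. C15 comes from the ylide instead of 7, and steps 4 and 5 are bypassed.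

**Step 7.** Hydride may attack at sulfur (S–O cleavage back to 12), or displacement may fail. C15 is neopentylic, axial, syn to the C10 methyl and inductively deactivated by the geminal aryloxy group.

Fallback, from 12, returning at 14: Dess–Martin oxidation (NaHCO3, CH2Cl2) to the non-enolisable aldehyde 4α-aryloxy-11-O-TES-4'-O-TIPS-eudesman-15-al F2; condensation with TsNHNH2 (EtOH, 40 °C) to the tosylhydrazone F3; Caglioti-type reduction with catecholborane (CHCl3, 0 °C), then NaOAc·3H2O and gentle warming, to lose sulfinate and dinitrogen and leave the methyl group of 14. No nucleophilic substitution at the neopentyl carbon is needed.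

**Step 3.** Site selectivity between the two phenols may be insufficient, since each has one ortho substituent; the result would be mixed mono-ethers and over-silylation.

Fallback, returning at 6: this one does not start from a numbered compound. It replaces 5 by two monoaryl building blocks so that the phenols are never equivalent.
- 2-Allyl-4-bromophenol F4 is silylated (TIPSCl, imidazole) to its TIPS ether F5.
- Miyaura borylation (B2pin2, PdCl2(dppf), KOAc, dioxane) gives the pinacol boronate F6.
- Suzuki coupling of F6 with 4-allyl-2-bromophenol F7 (Pd catalyst, K3PO4, dioxane–water) gives 6 with unambiguous regiochemistry.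

**Step 5.** Reduction of the hindered axial carboxylate may be incomplete at temperatures mild enough to keep the aryl O–Si bond; loss of that protecting group would expose a phenol that competes in step 6.

Fallback, from 11, returning at 12: esterification with TMSCHN2 (toluene–MeOH) to the methyl ester F8, then DIBAL-H (CH2Cl2, −78 → 0 °C). This moves the reduction to a neutral ester and a cold, non-nucleophilic aluminium hydride.

## Further compounds

F1 | step 4 | 4β,15-epoxy-11-triethylsilyloxyeudesmane (epoxide O β, CH2 α) | O1C[C@@]13CCC[C@]2(C)CC[C@@H](C(C)(C)O[Si](CC)(CC)CC)C[C@H]23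
F2 | step 7 | 4α-aryloxy-11-O-TES-4'-O-TIPS-eudesman-15-al | C=CCc1ccc(O[C@]2(C=O)CCC[C@]3(C)CC[C@@H](C(C)(C)O[Si](CC)(CC)CC)C[C@H]32)c(-c2ccc(O[Si](C(C)C)(C(C)C)C(C)C)c(CC=C)c2)c1
F3 | step 7 | (E)-tosylhydrazone of F2 | C=CCc1ccc(O[C@]2(/C=N/NS(=O)(=O)c4ccc(C)cc4)CCC[C@]3(C)CC[C@@H](C(C)(C)O[Si](CC)(CC)CC)C[C@H]32)c(-c2ccc(O[Si](C(C)C)(C(C)C)C(C)C)c(CC=C)c2)c1
F4 | step 3 | 2-allyl-4-bromophenol | C=CCc1cc(Br)ccc1O
F5 | step 3 | (2-allyl-4-bromophenoxy)triisopropylsilane | C=CCc1cc(Br)ccc1O[Si](C(C)C)(C(C)C)C(C)C
F6 | step 3 | 2-[3-allyl-4-(triisopropylsilyloxy)phenyl]-4,4,5,5-tetramethyl-1,3,2-dioxaborolane | C=CCc1cc(B2OC(C)(C)C(C)(C)O2)ccc1O[Si](C(C)C)(C(C)C)C(C)C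
F7 | step 3 | 4-allyl-2-bromophenol | C=CCc1ccc(O)c(Br)c1
F8 | step 5 | methyl 4α-aryloxy-11-O-TES-4'-O-TIPS-eudesman-15-oate | C=CCc1ccc(O[C@]2(C(=O)OC)CCC[C@]3(C)CC[C@@H](C(C)(C)O[Si](CC)(CC)CC)C[C@H]32)c(-c2ccc(O[Si](C(C)C)(C(C)C)C(C)C)c(CC=C)c2)c1
A1 | alternative 1 | (5R)-dihydrocarvone (C2 epimers) | O=C1C[C@H](C(C)=C)CCC1C
A2 | alternative 1 | ethyl vinyl ketone | CCC(=O)C=C
A3 | alternative 1 | (+)-α-cyperone | CC1=C2C[C@H](C(C)=C)CC[C@@]2(C)CCC1=O
A4 | alternative 2 | (2E,6E)-farnesyl diphosphate | CC(C)=CCC/C(C)=C/CC/C(C)=C/COP(=O)(O)OP(=O)(O)O
A5 | alternative 2 | cryptomeridiol | O[C@]1(C)CCC[C@]2(C)CC[C@@H](C(C)(C)O)C[C@H]21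
A6 | alternative 3 | elemol | C=C[C@]1(C)CC[C@@H](C(C)(C)O)C[C@H]1C(C)=C
A7 | alternative 3 | 11-O-triethylsilylelemol | C=C[C@]1(C)CC[C@@H](C(C)(C)O[Si](CC)(CC)CC)C[C@H]1C(C)=C
A8 | alternative 3 | 4-bromo-2-iodophenol | Oc1ccc(Br)cc1I
A9 | alternative 3 | 4α-(4-bromo-2-iodophenoxy)-11-triethylsilyloxy-eudesm-1-ene | Brc1ccc(O[C@]2(C)CC=C[C@]3(C)CC[C@@H](C(C)(C)O[Si](CC)(CC)CC)C[C@H]32)c(I)c1
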